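## Structural features

6-Prenylisocaviunin (26) is an isoflavone: benzene ring A is fused through C4a–C8a to the 4-pyranone ring C, and benzene ring B is joined to C3 of ring C by the single bond C3–C1'. There is no stereocentre; the only alkene outside the rings is the trisubstituted double bond of the 3-methylbut-2-enyl chain on C6, which has no geometry to set. Ring A is fully substituted and carries four oxygens in a 1,2,3,5 pattern: O1 on C8a, OMe on C8, OH on C7 and OH on C5 (hydrogen-bonded to the C4 carbonyl), with the prenyl chain on C6 between the two phenols. Ring B is a 2',4',5'-trimethoxyphenyl group whose only hydrogens sit on C3' and C6'. The fragile points are the prenyl group between two free phenols (acid closes it to a dimethylchroman), C2 of the pyranone (nucleophiles add there and base opens the ring), and both electron-rich rings (oxidants). The difficulty is regiochemical: ring C must be closed onto the oxygen next to the methoxy group (the other ortho oxygen would give the 6-methoxy isomer), and the five-carbon chain must arrive at C6 as a linear prenyl group. The key step exploits ring B: the oxygens on C2' and C5' are para, a further methoxy sits on C4', and C1' carries the chromone. This is the 4-alkoxyphenol pattern that an alkoxy(alkenyl)carbene carbon (C5'), its alkene (C4', C3'), one CO (C2') and a terminal alkyne (C1', C6') assemble.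

## Logic of the disconnections

26 to 25: the bond between C6 and the side-chain CH2 is cut by a retro-[3,3] shift, which moves the five-carbon unit onto O7 as a tertiary allyl ether. C6 is the only ortho carbon of O7 that bears hydrogen, and the sigmatropic shift inverts the allyl unit, so a tertiary ether delivers the linear chain. The gain is that C–C bond formation at a crowded carbon becomes intramolecular and regiodefined. The forward step must run without acid, so that the ether does not ionize and the product does not close to a chroman.

25 to 22 and 24: the O7–C bond is cut. The C7 hydroxyl is the acidic, non-chelated one, so it can be alkylated in the presence of the C5 hydroxyl. This separates the whole isoflavone core from the C5 unit. The forward step must attack the substituted end of the allyl unit. 24 goes back to 23 by cutting the carbonate C–O bond.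

22 to 21 to 20: the benzyl and acetal groups on O5 and O7 are put back, then the O–CH3 bond at C2' is cut. Deprotection is placed before the prenyl group exists, so no acid or Lewis acid ever meets it. 20 has exactly one free phenol, so the forward methylation needs no selectivity.

20 to 13 and 18: the bonds C5'–C6', C1'–C2' and C2'–C3' are cut and ring B disappears. What remains is a terminal alkyne on C3, a two-carbon alkenyl carbene unit and one CO. The trioxygenated ring is thus traded for small building blocks with its substitution pattern fixed by the mechanism. The forward step must insert the alkyne with the chromone carbon next to the CO-derived carbon and must end in phenol formation.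

18 to 14 and 15: the carbene carbon–vinyl carbon bond and the O–CH3 bond are cut, leaving a metalated enol ether, a CO ligand of 15 and a methylating agent. The forward step needs a hard alkylating agent for the acylmetalate and cold handling.

13 to 12 to 10 and 11: the C–Si bond and then the C3–C(sp) bond are cut. An iodide on C3 of the pyranone is the standard handle for sp–sp2 coupling. The forward steps must avoid nucleophilic bases that add to C2.

10 to 8 (through 9): O1–C2, C2–C3 and C3–I are cut. C2 comes from a formamide acetal and the iodine from I2. This reduces ring C to an ortho-hydroxyacetophenone. The demand is that the only free phenol of 8 is the one next to the methoxy group, because that phenol becomes O1.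

8 to 7 to 5: the acetal on the ortho oxygen is put back, and the aryl–acetyl bond (C4a–C4) is cut to an aryllithium. The benzyl ether on the other ortho oxygen is what makes the unmasking unambiguous. Lithiation needs a hydrogen flanked by two oxygens, and 5 has two equivalent ones.

5 to 4 to 2 to 1: the O–benzyl bond, then the C–O bond of the future C5 oxygen (through a C–B bond), then the two acetal O–C bonds are cut. 1 has only three of the four ring-A oxygens, and the missing one lies meta to both hydroxyls, where only a sterically controlled C–H borylation reaches. The forward borylation must leave the acetals alone and hit the one unhindered C–H.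

## Other disconnections considered

Alternative 1: the cut is C8–C8a, with C5–C8 of ring A coming from a squaric ester. In the forward key step, heating the cyclobutenone A2 (2-tert-butoxy-4-(methoxymethoxy)-3-prenyl-4-[4-oxo-5-(2,4,5-trimethoxyphenyl)pyran-3-yl]cyclobutenone) opens the four-membered ring to a ketene. The ketene carbon closes in a six-electron electrocyclization onto the pyranone CH next to the ring oxygen, and tautomerization gives the 8-phenol A1 (7-tert-butoxy-8-hydroxy-5-(methoxymethoxy)-6-prenyl-3-(2,4,5-trimethoxyphenyl)chromen-4-one).
- In favour: ring A is formed fully substituted, with the prenyl chain already on C6 and three differently masked oxygens. Neither a late prenylation nor the choice of which oxygen becomes O1 arises. On this structural point it is better than the chosen plan. It is also better in needing no stoichiometric metal.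
- Against: A2 requires a C3-metalated 5-aryl-4-pyranone to add to a cyclobutenedione. That nucleophile sits on a Michael acceptor and has little precedent.
- Against: the substituent order in A2 (alkoxy next to the carbonyl carbon, prenyl next to the carbinol carbon) is the reverse of what direct addition to an alkoxy-alkyl cyclobutenedione delivers, so a carbonyl transposition is needed.
- Against: A1 still needs 8-O-methylation and acidic removal of the tert-butyl and acetal groups with the prenyl chain already between two emerging phenols, which is where chroman formation is most likely.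
- Comparison: mechanistically the two plans are equal in kind, since both close a benzene ring by electrocyclization of a dienylketene, here metal-free and there on chromium. In step count the alternative is about equal on paper, but more of its steps lack close precedent.

Alternative 2: the cut is O1–C8a. In the forward key step, a hypervalent iodine oxidant in aqueous acetonitrile takes the para-methoxyphenol ring of the enaminone A4 (1-[4-(benzyloxy)-2-hydroxy-5-methoxyphenyl]-3-(dimethylamino)-2-(2,4,5-trimethoxyphenyl)prop-2-en-1-one) to the quinone level. The enaminone is hydrolysed, the enol oxygen adds to the quinone carbon that becomes C8a, and tautomerization gives the hydroquinone A3 (7-(benzyloxy)-5,8-dihydroxy-3-(2,4,5-trimethoxyphenyl)chromen-4-one).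
- In favour: ring B is bought as part of an arylacetic acid unit and the ketone behind A4 comes from plain acylation chemistry. The route is shorter and uses no chromium, so it is better in step economy.
- In favour: the position of O1 is fixed by the quinone, which equals the chosen plan in regiocontrol. The 8-hydroxyl of A3 can be methylated selectively because the 5-hydroxyl is chelated.
- Against: the C8 methoxy group is destroyed and then rebuilt.
- Against: the oxidant can also attack ring B (a 1,2,4-trimethoxybenzene) and the hydroquinone A3 itself. Water competes with the enol for the quinone, and A3 is air-sensitive.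
- Comparison: a late prenylation after debenzylation is still needed, so the endgame is equal to that of the chosen plan. Mechanistically it is a polar oxidative dearomatization and conjugate addition, against an organometallic template in the chosen plan.

Alternative 3: the cut is C4–C4a. In the forward key step, the acrylic acid A6 ((2Z)-3-[3,5-bis(benzyloxy)-2-methoxyphenoxy]-2-(2,4,5-trimethoxyphenyl)prop-2-enoic acid), activated with trifluoroacetic anhydride, acylates the ring carbon ortho to the ether oxygen. This gives A5 (5,7-bis(benzyloxy)-8-methoxy-3-(2,4,5-trimethoxyphenyl)chromen-4-one).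
- In favour: only one ortho carbon is free, since the other carries the methoxy group. The 6-methoxy isomer cannot form, which equals the chosen plan.
- In favour: the attacked carbon is flanked by one benzyloxy group and para to the other, so it is highly nucleophilic. No metal is needed and ring B is bought, so from the phenol onward it is better in step economy.
- Against: it needs a phenol whose free hydroxyl is the one next to the methoxy group, with the other two oxygens benzylated. The differentiation problem that costs the chosen plan five steps is moved, not removed.
- Against: A6 must hold acid and aryloxy group cis, and its enol ether link is labile under the anhydride and acid conditions. Benzyl groups on a phloroglucinol-type ring can migrate to carbon in strong acid.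
- Comparison: debenzylation and late prenylation follow as in the chosen plan. Mechanistically it is a classical electrophilic aromatic substitution.

The carbene route is kept because it builds the oxygenation pattern of ring B in one step from simple parts, with the regiochemistry fixed by the terminal alkyne. Alternatives 2 and 3 are more economical because ring B can be bought.

Key step: step 10

Remark on the chemistry: 2-methoxyresorcinol carries only three of the four ring-A oxygens (those of C8a, C8 and C7), so the C5 oxygen is added by C–H borylation and oxidation and is kept as a benzyl ether, which leaves the phenol next to the methoxy group as the only one that can close ring C; carbonate 24 is made in one step because its commercial supply is uncertain.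

## Route

Step 1
Reactants: 1 2-methoxyresorcinol (2-methoxybenzene-1,3-diol)
Product: 2 2-methoxy-1,3-bis(methoxymethoxy)benzene
Conditions: NaH (2.4 equiv), MOMCl (2.4 equiv), DMF, 0 °C → rt
Reagents that add atoms: chloromethyl methyl ether, COCCl
Why: Double O-alkylation of the bis-phenoxide (Williamson-type acetal ether formation); the two hydroxyls are equivalent, so a single product is expected, and the acetals later direct the lithiation.

Step 2
Reactants: 2 2-methoxy-1,3-bis(methoxymethoxy)benzene
Product: 4 4-methoxy-3,5-bis(methoxymethoxy)phenol, via arylboronate 3 (not isolated)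
Conditions: B2pin2 (0.7 equiv), [Ir(OMe)(cod)]2 (1.5 mol %), 4,4'-di-tert-butyl-2,2'-bipyridine (3 mol %), THF, 80 °C; then 30% H2O2, aq. NaOH, 0 °C → rt
Reagents that add atoms: hydrogen peroxide, OO; bis(pinacolato)diboron, CC1(C)OB(OC1(C)C)B1OC(C)(C)C(C)(C)O1 (boron of 3 only)
Why: Iridium-catalysed aromatic C–H borylation is governed by sterics, and C5 is the only C–H of 2 without an ortho substituent; basic peroxide then converts C–B into C–OH while the acetals survive (borylation–oxidation route to meta-substituted phenols). This supplies the fourth oxygen of ring A, the future C5 oxygen.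

Step 3
Reactants: 4 4-methoxy-3,5-bis(methoxymethoxy)phenol
Product: 5 5-(benzyloxy)-2-methoxy-1,3-bis(methoxymethoxy)benzene
Conditions: BnBr, K2CO3, DMF, rt
Reagents that add atoms: benzyl bromide, BrCc1ccccc1
Why: Williamson etherification of the only free phenol; the benzyl group marks this oxygen as different from the two acetal-protected ones, which is what later makes the choice of O1 unambiguous.

Step 4
Reactants: 5 5-(benzyloxy)-2-methoxy-1,3-bis(methoxymethoxy)benzene
Product: 7 1-[6-(benzyloxy)-3-methoxy-2,4-bis(methoxymethoxy)phenyl]ethan-1-one, via aryllithium 6 (not isolated)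
Conditions: n-BuLi (1.2 equiv), TMEDA, THF, 0 °C; MeC(O)N(OMe)Me, −78 → 0 °C; H2O
Reagents that add atoms: N-methoxy-N-methylacetamide, CON(C)C(C)=O; n-butyllithium, [Li]CCCC (lithium of 6 only)
Why: Directed ortho-metalation: the two ring hydrogens of 5 are equivalent and each lies between an acetal oxygen and the benzyloxy group, so one aryllithium forms; acylation with the N-methoxy-N-methylamide stops at the ketone through the chelated tetrahedral adduct.

Step 5
Reactants: 7 1-[6-(benzyloxy)-3-methoxy-2,4-bis(methoxymethoxy)phenyl]ethan-1-one
Product: 8 1-[6-(benzyloxy)-2-hydroxy-3-methoxy-4-(methoxymethoxy)phenyl]ethan-1-one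
Conditions: HCl (0.1 M), MeOH, 0 °C → rt, stopped at full conversion of 7
Reagents that add atoms: none
Why: Acid-catalysed transacetalization; the acetal ortho to the ketone should cleave faster than the para one because the phenol set free is hydrogen-bonded to the carbonyl, and the benzyl ether is inert. The liberated phenol is the one next to the methoxy group, so ring closure can only give the 8-methoxy chromone.

Step 6
Reactants: 8 1-[6-(benzyloxy)-2-hydroxy-3-methoxy-4-(methoxymethoxy)phenyl]ethan-1-one
Product: 10 5-(benzyloxy)-3-iodo-8-methoxy-7-(methoxymethoxy)chromen-4-one, via enaminone 9 (not isolated)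
Conditions: Me2NCH(OMe)2 (3 equiv), toluene, 90 °C; evaporate; I2 (1.5 equiv), CHCl3, rt
Reagents that add atoms: N,N-dimethylformamide dimethyl acetal, COC(OC)N(C)C; iodine, II
Why: Condensation of the methyl ketone with the formamide acetal gives the (E)-enaminone; iodination at its α-carbon, attack of the phenol on the iminium carbon and loss of dimethylamine close ring C (the standard enaminone route to 3-iodochromones).

Step 7
Reactants: 10 5-(benzyloxy)-3-iodo-8-methoxy-7-(methoxymethoxy)chromen-4-one; 11 trimethylsilylacetylene
Product: 12 5-(benzyloxy)-8-methoxy-7-(methoxymethoxy)-3-[(trimethylsilyl)ethynyl]chromen-4-one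
Conditions: PdCl2(PPh3)2 (3 mol %), CuI (6 mol %), Et3N (3 equiv), THF, rt
Reagents that add atoms: none
Why: Sonogashira coupling at the C3 iodide, an activated alkenyl-type iodide next to the carbonyl; a tertiary amine base is used because secondary amines add to C2 of chromones.

Step 8
Reactants: 12 5-(benzyloxy)-8-methoxy-7-(methoxymethoxy)-3-[(trimethylsilyl)ethynyl]chromen-4-one
Product: 13 5-(benzyloxy)-3-ethynyl-8-methoxy-7-(methoxymethoxy)chromen-4-one
Conditions: Bu4NF (1.1 equiv), AcOH (1.2 equiv), THF, −20 → 0 °C
Reagents that add atoms: none
Why: Fluoride-induced cleavage of the C(sp)–Si bond; acetic acid buffers the medium so that neither fluoride nor the acetylide attacks C2 of the pyranone.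

Step 9
Reactants: 14 methyl vinyl ether; 15 chromium hexacarbonyl, Cr(CO)6
Product: 18 pentacarbonyl[methoxy(1-methoxyvinyl)carbene]chromium, via 1-methoxyvinyllithium 16 (not isolated), via lithium acylchromate 17 (not isolated)
Conditions: t-BuLi, THF, −78 → 0 °C; Cr(CO)6, Et2O, 0 °C → rt; Me3OBF4, CH2Cl2, 0 °C; used at once
Reagents that add atoms: trimethyloxonium tetrafluoroborate, C[O+](C)C.F[B-](F)(F)F; tert-butyllithium, [Li]C(C)(C)C (lithium of 16 and 17 only)
Why: Standard synthesis of alkoxycarbene complexes of zerovalent chromium: the α-lithiated enol ether adds to a CO ligand to give the acylmetalate, and the hard oxonium salt methylates its oxygen.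

Step 10
Reactants: 13 5-(benzyloxy)-3-ethynyl-8-methoxy-7-(methoxymethoxy)chromen-4-one; 18 pentacarbonyl[methoxy(1-methoxyvinyl)carbene]chromium
Product: 20 5-(benzyloxy)-3-(2-hydroxy-4,5-dimethoxyphenyl)-8-methoxy-7-(methoxymethoxy)chromen-4-one, via tricarbonylchromium complex 19 (not isolated)
Conditions: 18 (1.5 equiv), THF (0.05 M), 50 °C, Ar; then air, MeCN, rt
Reagents that add atoms: none
Why: Heating releases one CO from 18, and the alkyne of 13 coordinates to the zerovalent chromium and inserts into the Cr=C bond, joining its CH carbon to the former carbene carbon (C5'–C6') and leaving the chromone-bearing carbon as the new carbene carbon. A CO ligand then inserts at that carbon (C1'–C2') to give a chromium-bound dienylketene, whose ketene carbon closes onto the CH2 end of the methoxyvinyl group (C2'–C3'); enolization gives the phenol as its Cr(CO)3 complex 19, and air strips the metal to leave 20. The closest known reaction type is the Dötz benzannulation of alkenyl(alkoxy)carbene complexes of chromium with terminal aryl-type alkynes to 4-alkoxyphenols. Ring B is closed by a six-electron electrocyclization of the metal-bound dienylketene, not by an ionic cyclization, and no stereocentre is formed. The selectivity that matters is the direction of alkyne insertion: the bulkier alkyne substituent (the chromon-3-yl group) ends next to the CO-derived carbon and the alkyne hydrogen next to C5', which places the chromone on C1' between C2'(OH) and C6'(H). Phenol formation should prevail over cyclopentannulation or furan formation because alkenyl complexes insert CO readily in an ether solvent at moderate temperature and high dilution, and because the C4 carbonyl could trap the vinylcarbene only through a four-membered ring. The benzyl ether, the acetal and the pyranone double bond are spectators at 50 °C.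

Step 11
Reactants: 20 5-(benzyloxy)-3-(2-hydroxy-4,5-dimethoxyphenyl)-8-methoxy-7-(methoxymethoxy)chromen-4-one
Product: 21 5-(benzyloxy)-8-methoxy-7-(methoxymethoxy)-3-(2,4,5-trimethoxyphenyl)chromen-4-one
Conditions: MeI, K2CO3, acetone, 40 °C
Reagents that add atoms: iodomethane, CI
Why: Williamson methylation of the only free phenol (C2'–OH); it also removes the air-sensitive hydroquinone monoether function of ring B.

Step 12
Reactants: 21 5-(benzyloxy)-8-methoxy-7-(methoxymethoxy)-3-(2,4,5-trimethoxyphenyl)chromen-4-one
Product: 22 isocaviunin, 5,7-dihydroxy-8-methoxy-3-(2,4,5-trimethoxyphenyl)chromen-4-one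
Conditions: BCl3 (1 M in CH2Cl2, 4 equiv), C6HMe5 (3 equiv), CH2Cl2, −78 → −20 °C; MeOH
Reagents that add atoms: none
Why: Lewis-acid ether cleavage: BCl3 removes the benzyl group on the carbonyl-chelated O5 and the acetal on O7 at low temperature, pentamethylbenzene traps the benzyl cation so that it does not alkylate C6, and the methyl ethers survive. Both groups are removed before the prenyl chain exists.

Step 13
Reactants: 23 2-methylbut-3-en-2-ol
Product: 24 tert-butyl 2-methylbut-3-en-2-yl carbonate
Conditions: n-BuLi, THF, −78 °C; Boc2O, −78 °C → rt
Reagents that add atoms: di-tert-butyl dicarbonate, CC(C)(C)OC(=O)OC(=O)OC(C)(C)C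
Why: Acylation of the lithium alkoxide of a tertiary allylic alcohol by the dicarbonate, the usual preparation of allylic carbonates for palladium-catalysed allylation.

Step 14
Reactants: 22 isocaviunin; 24 tert-butyl 2-methylbut-3-en-2-yl carbonate
Product: 25 5-hydroxy-8-methoxy-7-[(2-methylbut-3-en-2-yl)oxy]-3-(2,4,5-trimethoxyphenyl)chromen-4-one
Conditions: 24 (1.5 equiv), Pd(PPh3)4 (5 mol %), THF, 0 °C → rt
Reagents that add atoms: none
Why: Tsuji–Trost O-allylation: zerovalent palladium ionizes the carbonate, the tert-butoxide set free deprotonates the acidic C7 hydroxyl (the C5 hydroxyl stays chelated), and the phenoxide attacks the substituted end of the dimethylallyl–palladium unit to give the tertiary ether as the kinetic product.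

Step 15
Reactants: 25 5-hydroxy-8-methoxy-7-[(2-methylbut-3-en-2-yl)oxy]-3-(2,4,5-trimethoxyphenyl)chromen-4-one
Product: 26 6-prenylisocaviunin, 5,7-dihydroxy-8-methoxy-6-(3-methylbut-2-en-1-yl)-3-(2,4,5-trimethoxyphenyl)chromen-4-one
Conditions: PhNEt2, 130 °C
Reagents that add atoms: none
Why: Aromatic Claisen rearrangement: the [3,3] shift can end productively only on C6, because C8 carries the methoxy group, and the inversion of the allyl unit turns the tertiary ether into the linear prenyl chain; tautomerization restores the C7 phenol, and the basic solvent suppresses acid-induced chroman formation.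

## Compound list

1 | 2-methoxyresorcinol (2-methoxybenzene-1,3-diol) | COc1c(O)cccc1O | starting material
2 | 2-methoxy-1,3-bis(methoxymethoxy)benzene | COCOc1cccc(OCOC)c1OC | intermediate
3 | 2-[4-methoxy-3,5-bis(methoxymethoxy)phenyl]-4,4,5,5-tetramethyl-1,3,2-dioxaborolane (not isolated) | COCOc1cc(B2OC(C)(C)C(C)(C)O2)cc(OCOC)c1OC | intermediate
4 | 4-methoxy-3,5-bis(methoxymethoxy)phenol | COCOc1cc(O)cc(OCOC)c1OC | intermediate
5 | 5-(benzyloxy)-2-methoxy-1,3-bis(methoxymethoxy)benzene | COCOc1cc(OCc2ccccc2)cc(OCOC)c1OC | intermediate
6 | [6-(benzyloxy)-3-methoxy-2,4-bis(methoxymethoxy)phenyl]lithium (not isolated) | [Li]c1c(OCOC)c(OC)c(OCOC)cc1OCc1ccccc1 | intermediate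
7 | 1-[6-(benzyloxy)-3-methoxy-2,4-bis(methoxymethoxy)phenyl]ethan-1-one | CC(=O)c1c(OCOC)c(OC)c(OCOC)cc1OCc1ccccc1 | intermediate
8 | 1-[6-(benzyloxy)-2-hydroxy-3-methoxy-4-(methoxymethoxy)phenyl]ethan-1-one | CC(=O)c1c(O)c(OC)c(OCOC)cc1OCc1ccccc1 | intermediate
9 | (2E)-1-[6-(benzyloxy)-2-hydroxy-3-methoxy-4-(methoxymethoxy)phenyl]-3-(dimethylamino)prop-2-en-1-one (not isolated) | CN(C)/C=C/C(=O)c1c(O)c(OC)c(OCOC)cc1OCc1ccccc1 | intermediate
10 | 5-(benzyloxy)-3-iodo-8-methoxy-7-(methoxymethoxy)chromen-4-one | O=c1c(I)coc2c(OC)c(OCOC)cc(OCc3ccccc3)c12 | intermediate
11 | trimethylsilylacetylene | C#C[Si](C)(C)C | starting material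
12 | 5-(benzyloxy)-8-methoxy-7-(methoxymethoxy)-3-[(trimethylsilyl)ethynyl]chromen-4-one | C[Si](C)(C)C#Cc1coc2c(OC)c(OCOC)cc(OCc3ccccc3)c2c1=O | intermediate
13 | 5-(benzyloxy)-3-ethynyl-8-methoxy-7-(methoxymethoxy)chromen-4-one | C#Cc1coc2c(OC)c(OCOC)cc(OCc3ccccc3)c2c1=O | intermediate
14 | methyl vinyl ether | COC=C | starting material
15 | chromium hexacarbonyl, Cr(CO)6 | O=C=[Cr](=C=O)(=C=O)(=C=O)(=C=O)=C=O | starting material
16 | (1-methoxyvinyl)lithium (not isolated) | [Li]C(=C)OC | intermediate
17 | lithium pentacarbonyl(2-methoxyprop-2-enoyl)chromate (not isolated) | [Li+].C=C(OC)C([O-])=[Cr](=C=O)(=C=O)(=C=O)(=C=O)=C=O | intermediate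
18 | pentacarbonyl[methoxy(1-methoxyvinyl)carbene]chromium | COC(C(OC)=C)=[Cr](=C=O)(=C=O)(=C=O)(=C=O)=C=O | intermediate
19 | tricarbonylchromium complex of 20, Cr(CO)3 bound η6 to ring B (not isolated; the η6 bond is written as a dot) | COc1cc(O)c(-c2coc3c(OC)c(OCOC)cc(OCc4ccccc4)c3c2=O)cc1OC.O=C=[Cr](=C=O)=C=O | intermediate
20 | 5-(benzyloxy)-3-(2-hydroxy-4,5-dimethoxyphenyl)-8-methoxy-7-(methoxymethoxy)chromen-4-one | COc1cc(O)c(-c2coc3c(OC)c(OCOC)cc(OCc4ccccc4)c3c2=O)cc1OC | intermediate
21 | 5-(benzyloxy)-8-methoxy-7-(methoxymethoxy)-3-(2,4,5-trimethoxyphenyl)chromen-4-one | COc1cc(OC)c(-c2coc3c(OC)c(OCOC)cc(OCc4ccccc4)c3c2=O)cc1OC | intermediate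
22 | isocaviunin, 5,7-dihydroxy-8-methoxy-3-(2,4,5-trimethoxyphenyl)chromen-4-one | COc1cc(OC)c(-c2coc3c(OC)c(O)cc(O)c3c2=O)cc1OC | intermediate
23 | 2-methylbut-3-en-2-ol | CC(C)(O)C=C | starting material
24 | tert-butyl 2-methylbut-3-en-2-yl carbonate | CC(C)(C)OC(=O)OC(C)(C)C=C | intermediate
25 | 5-hydroxy-8-methoxy-7-[(2-methylbut-3-en-2-yl)oxy]-3-(2,4,5-trimethoxyphenyl)chromen-4-one | COc1cc(OC)c(-c2coc3c(OC)c(OC(C)(C)C=C)cc(O)c3c2=O)cc1OC | intermediate
26 | 6-prenylisocaviunin, 5,7-dihydroxy-8-methoxy-6-(3-methylbut-2-en-1-yl)-3-(2,4,5-trimethoxyphenyl)chromen-4-one | COc1cc(OC)c(-c2coc3c(OC)c(O)c(CC=C(C)C)c(O)c3c2=O)cc1OC | target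

## Step count and least certain steps

Total: 15 steps. Longest linear sequence: 13 steps (steps 1–8, 10–12, 14 and 15); steps 9 and 13 are one-step side branches.

Step 10 (key step). The most likely failure is diversion of the vinylcarbene or ketene intermediates away from CO insertion and electrocyclization (cyclopentannulation, cyclobutenone formation, alkyne oligomerization). Coordination of the C4 carbonyl to chromium could help this, and the α-methoxyvinyl complex 18 may decompose before it inserts. Oxidation of the electron-rich 4-methoxyphenol to a quinone during air demetalation is a second hazard. Fallback: starting from 10, a Suzuki–Miyaura coupling with commercial (2,4,5-trimethoxyphenyl)boronic acid (Pd(PPh3)4, Na2CO3, DME/H2O, 80 °C) would give 21 directly, where the route is rejoined. Ring B is then bought instead of built, and this fallback makes no new compound (F0).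

Step 5. The likely failure is loss of selectivity in the acetal cleavage: the para acetal may hydrolyse at a similar rate, because the rate gap between ortho and para acetals is modest. Fallback: starting from 7, both acetals would be removed with stronger methanolic HCl to give 1-[6-(benzyloxy)-2,4-dihydroxy-3-methoxyphenyl]ethan-1-one F1. The non-chelated para hydroxyl of F1 would then be re-protected alone with MOMCl (1.05 equiv) and i-Pr2NEt in CH2Cl2 at 0 °C, which returns to the route at 8.

Step 8. The likely failure is nucleophilic opening of the pyranone at C2 by fluoride or by the acetylide, or base-induced oligomerization of the terminal alkyne. Fallback: starting from 10, a Negishi coupling with ethynylzinc bromide (from ethynylmagnesium bromide and ZnBr2; Pd(PPh3)4, THF, rt) would give 13 directly without a silyl group. It rejoins at 13 and makes no new compound (F0).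

Step 14. The likely failure is isomerization of the kinetic tertiary ether to the linear O-prenyl ether by renewed ionization, since the C7 phenoxide is a good leaving group, or competing C-allylation. Fallback: starting from 22, O-alkylation with 3-chloro-3-methylbut-1-yne (K2CO3, KI, CuI cat., acetone, 50 °C) would give 5-hydroxy-8-methoxy-7-[(2-methylbut-3-yn-2-yl)oxy]-3-(2,4,5-trimethoxyphenyl)chromen-4-one F2. Semihydrogenation of F2 (H2, Pd/CaCO3 poisoned with Pb(OAc)2, quinoline, EtOAc) returns to the route at 25.

Step 15. The likely failure is fragmentation of the tertiary allyl ether (loss of isoprene back to 22) or acid-induced closure of the product to a dimethylchroman instead of a clean [3,3] shift. Fallback: starting from 22, direct C-alkylation of the C7 phenoxide with prenyl bromide (NaOMe, MeOH, 0 °C → rt) would give 26. C6 is the only free ring-A carbon, but O-alkylation competes and a modest conversion has to be accepted. This fallback makes no new compound (F0).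

## Further compounds

F1 | step 5 | 1-[6-(benzyloxy)-2,4-dihydroxy-3-methoxyphenyl]ethan-1-one | CC(=O)c1c(O)c(OC)c(O)cc1OCc1ccccc1
F0 | step 8 | none | none
F0 | step 10 | none | none
F2 | step 14 | 5-hydroxy-8-methoxy-7-[(2-methylbut-3-yn-2-yl)oxy]-3-(2,4,5-trimethoxyphenyl)chromen-4-one | COc1cc(OC)c(-c2coc3c(OC)c(OC(C)(C)C#C)cc(O)c3c2=O)cc1OC
F0 | step 15 | none | none
A1 | alternative 1 | 7-tert-butoxy-8-hydroxy-5-(methoxymethoxy)-6-(3-methylbut-2-en-1-yl)-3-(2,4,5-trimethoxyphenyl)chromen-4-one | COCOc1c(CC=C(C)C)c(OC(C)(C)C)c(O)c2occ(-c3cc(OC)c(OC)cc3OC)c(=O)c12
A2 | alternative 1 | 2-tert-butoxy-4-(methoxymethoxy)-3-(3-methylbut-2-en-1-yl)-4-[4-oxo-5-(2,4,5-trimethoxyphenyl)-4H-pyran-3-yl]cyclobut-2-en-1-one (racemic) | O=C1C(OC(C)(C)C)=C(CC=C(C)C)C1(OCOC)c1cocc(-c2cc(OC)c(OC)cc2OC)c1=O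
A3 | alternative 2 | 7-(benzyloxy)-5,8-dihydroxy-3-(2,4,5-trimethoxyphenyl)chromen-4-one | COc1cc(OC)c(OC)cc1-c1coc2c(O)c(OCc3ccccc3)cc(O)c2c1=O
A4 | alternative 2 | (2E)-1-[4-(benzyloxy)-2-hydroxy-5-methoxyphenyl]-3-(dimethylamino)-2-(2,4,5-trimethoxyphenyl)prop-2-en-1-one | CN(C)/C=C(\c1cc(OC)c(OC)cc1OC)C(=O)c1cc(OC)c(OCc2ccccc2)cc1O
A5 | alternative 3 | 5,7-bis(benzyloxy)-8-methoxy-3-(2,4,5-trimethoxyphenyl)chromen-4-one | COc1cc(OC)c(OC)cc1-c1coc2c(OC)c(OCc3ccccc3)cc(OCc3ccccc3)c2c1=O
A6 | alternative 3 | (2Z)-3-[3,5-bis(benzyloxy)-2-methoxyphenoxy]-2-(2,4,5-trimethoxyphenyl)prop-2-enoic acid | OC(=O)/C(=C\Oc1cc(OCc2ccccc2)cc(OCc2ccccc2)c1OC)c1cc(OC)c(OC)cc1OC
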